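**Assumption:** natural (+)-β-eudesmol (CAS 473-15-4; 5α-H, 7β-side chain, 10β-Me) is accepted as a commercial chiral-pool starting material. It supplies C5, C7 and C10 unchanged, so only C4 is created in the route. Eudesmane numbering is used: C4 is the carbinol carbon bearing the C15 methyl, C5 the ring-fusion CH, C7 the carbon bearing C11 (CMe2O), C10 the angular-methyl carbon. The route is a paper proposal and has not been run.

## Retrosynthetic overview

1. Last bonds: C11 O–Si cleavage, then both allyl groups by one double cross-coupling of an aryl dibromide.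
2. The central phenolic OH comes from an aryl aldehyde (Dakin oxidation). That CHO first serves as the activating group for two sequential SNAr reactions on 4-bromo-2,6-difluorobenzaldehyde.
3. SNAr order: the C4 tertiary alkoxide first (tert-alkyl aryl ether, C4 configuration retained), then 4-bromophenol (diaryl ether).
4. The 4α-OH/4β-Me centre comes from α-face epoxidation and hydride opening of the exocyclic alkene of β-eudesmol, with C11-OH masked as its TES ether.
5. Rings: none is formed. The trans-decalin comes intact from β-eudesmol and both arenes are purchased.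

## Route

**Step 1**
Reactants: 1, (+)-β-eudesmol [(5S,7R,10R)-eudesm-4(15)-en-11-ol]
Product: 2, 11-(triethylsilyloxy)eudesm-4(15)-ene
Conditions: TESOTf, 2,6-lutidine, CH2Cl2, −78 → 0 °C
Reagents that add atoms: triethylsilyl triflate, CC[Si](CC)(CC)OS(=O)(=O)C(F)(F)F
Why: Silylation of the only (tertiary) hydroxyl with a silyl triflate masks C11-OH so that only the C4 alkoxide exists later; the lutidine buffer prevents alkene isomerisation and no stereocentre is touched.

**Step 2**
Reactants: 2
Product: 3, (4R,5R,7R,10R)-4,15-epoxy-11-(triethylsilyloxy)eudesmane (spiro-epoxide, oxygen α, CH2 β)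
Conditions: mCPBA, NaHCO3, CH2Cl2, 0 °C
Reagents that add atoms: mCPBA, OOC(=O)c1cccc(Cl)c1
Why: Prilezhaev epoxidation occurs from the α-face, anti to the syn-axial C10 angular methyl, which sets C4 with oxygen α; the minor β-epoxide is removed by chromatography.

**Step 3**
Reactants: 3
Product: 4, (4R,5R,7R,10R)-11-(triethylsilyloxy)eudesman-4-ol (11-O-TES-cryptomeridiol; 4α-OH, 4β-CH3)
Conditions: LiAlH4, THF, 0 °C → rt
Reagents that add atoms: none
Why: SN2 hydride opening of the 2,2-disubstituted epoxide at the unhindered CH2 leaves the C4–O bond intact, so the C4 configuration is retained and CH2 becomes the β-methyl.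

**Step 4**
Reactants: 4; 5, 4-bromo-2,6-difluorobenzaldehyde
Product: 6, 4-bromo-2-fluoro-6-{[(4R,5R,7R,10R)-11-(triethylsilyloxy)eudesman-4-yl]oxy}benzaldehyde
Conditions: KHMDS (1.05 equiv), THF, 0 °C; then 5 (1.3 equiv), 0 °C → rt
Reagents that add atoms: none
Why: SNAr (addition–elimination) of the potassium tert-alkoxide at a fluorine ortho to CHO stops at mono-substitution because the product is deactivated; the alkyl C4–O bond is not involved, so C4 is retained.

**Step 5**
Reactants: 6; 7, 4-bromophenol
Product: 8, 4-bromo-2-(4-bromophenoxy)-6-{[(4R,5R,7R,10R)-11-(triethylsilyloxy)eudesman-4-yl]oxy}benzaldehyde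
Conditions: Cs2CO3, DMF, 90 °C
Reagents that add atoms: none
Why: A second SNAr by phenoxide displaces the remaining CHO-activated ortho-fluorine (F far better than Br as leaving group, and the tert-alkoxy group is a poor one) to give the diaryl ether.

**Step 6**
Reactants: 8
Product: 9, 4-bromo-2-(4-bromophenoxy)-6-{[(4R,5R,7R,10R)-11-(triethylsilyloxy)eudesman-4-yl]oxy}phenol
Conditions: mCPBA, NaHCO3, CH2Cl2, 0 °C → rt; then K2CO3, MeOH, rt (aryl formate not isolated)
Reagents that add atoms: mCPBA, OOC(=O)c1cccc(Cl)c1 (supplies the phenol oxygen; the CHO carbon leaves as formate)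
Why: Dakin-type Baeyer–Villiger oxidation, in which the electron-rich 2,6-dioxygenated aryl migrates and the formate is methanolysed; no alkene is present yet and the buffer protects the acid-labile tert-alkyl aryl ether.

**Step 7**
Reactants: 9
Product: 10, 4-allyl-2-(4-allylphenoxy)-6-{[(4R,5R,7R,10R)-11-(triethylsilyloxy)eudesman-4-yl]oxy}phenol
Conditions: allylSnBu3 (3 equiv), Pd(PPh3)4 (10 mol %), DMF, 90 °C
Reagents that add atoms: allyltributylstannane, C=CC[Sn](CCCC)(CCCC)CCCC (two allyl groups)
Why: Double Migita–Kosugi–Stille coupling under neutral conditions tolerates the free phenol, the tert-alkyl ether and the silyl ether, and replaces both C(sp2)–Br bonds with allyl.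

**Step 8**
Reactants: 10
Product: 11, eudesobovatol A
Conditions: TBAF, THF, rt → 45 °C; NH4Cl work-up
Reagents that add atoms: none
Why: Fluoride-driven Si–O cleavage frees the C11 tertiary alcohol without acid, so the tert-alkyl aryl ether, the allyl groups and all four stereocentres are unaffected.

## Compound list

1 | (+)-β-eudesmol, 2-[(2R,4aR,8aS)-4a-methyl-8-methylidenedecahydronaphthalen-2-yl]propan-2-ol | C=C1CCC[C@]2(C)CC[C@@H](C(C)(C)O)C[C@@H]12 | starting material
2 | 11-(triethylsilyloxy)eudesm-4(15)-ene | C=C1CCC[C@]2(C)CC[C@@H](C(C)(C)O[Si](CC)(CC)CC)C[C@@H]12 | intermediate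
3 | (4R)-4α,15-epoxy-11-(triethylsilyloxy)eudesmane | C1O[C@@]12CCC[C@]3(C)CC[C@@H](C(C)(C)O[Si](CC)(CC)CC)C[C@@H]23 | intermediate
4 | (4R,5R,7R,10R)-11-(triethylsilyloxy)eudesman-4-ol | O[C@]1(C)CCC[C@]2(C)CC[C@@H](C(C)(C)O[Si](CC)(CC)CC)C[C@H]21 | intermediate
5 | 4-bromo-2,6-difluorobenzaldehyde | O=Cc1c(F)cc(Br)cc1F | starting material
6 | 4-bromo-2-fluoro-6-(11-TESO-eudesman-4α-yloxy)benzaldehyde | O=Cc1c(F)cc(Br)cc1O[C@]2(C)CCC[C@]3(C)CC[C@@H](C(C)(C)O[Si](CC)(CC)CC)C[C@H]32 | intermediate
7 | 4-bromophenol | Oc1ccc(Br)cc1 | starting material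
8 | 4-bromo-2-(4-bromophenoxy)-6-(11-TESO-eudesman-4α-yloxy)benzaldehyde | O=Cc1c(Oc2ccc(Br)cc2)cc(Br)cc1O[C@]2(C)CCC[C@]3(C)CC[C@@H](C(C)(C)O[Si](CC)(CC)CC)C[C@H]32 | intermediate
9 | 4-bromo-2-(4-bromophenoxy)-6-(11-TESO-eudesman-4α-yloxy)phenol | Oc1c(Oc2ccc(Br)cc2)cc(Br)cc1O[C@]2(C)CCC[C@]3(C)CC[C@@H](C(C)(C)O[Si](CC)(CC)CC)C[C@H]32 | intermediate
10 | 11-O-TES-eudesobovatol A | Oc1c(Oc2ccc(CC=C)cc2)cc(CC=C)cc1O[C@]2(C)CCC[C@]3(C)CC[C@@H](C(C)(C)O[Si](CC)(CC)CC)C[C@H]32 | intermediate
11 | eudesobovatol A | C=CCc1ccc(Oc2cc(CC=C)cc(O[C@]3(C)CCC[C@]4(C)CC[C@@H](C(C)(C)O)C[C@H]43)c2O)cc1 | target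

## Summary

Total step count: 8.
Longest linear sequence: 8 steps (from 1; 5 and 7 are used as purchased).

Three steps most likely to fail, each with a fallback that changes the approach:

1. **Step 4** (SNAr of a hindered tertiary alkoxide on an aldehyde-bearing arene; risks are steric retardation and carbonyl addition or Tishchenko-type side reactions). Fallback: make the C4–O bond from the alkene instead of the alkoxide, by Co(salen)-catalysed MHAT radical–polar-crossover Markovnikov hydroetherification of alkene 2 with a mono-MOM-protected 5-bromo-3-(4-bromophenoxy)catechol. Equatorial α-capture at C4, anti to the C10 methyl, is expected; this also removes steps 2–3 and 5–6.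

2. **Step 6** (Dakin oxidation of a di-ortho-substituted, hindered aldehyde; risks are slow reaction, over-oxidation to the acid, or acid-induced loss of the tert-alkyl group). Fallback: change the activating group to nitro by using 5-bromo-1,3-difluoro-2-nitrobenzene in steps 4–5. The hydroxyl is then installed by nitro reduction (Fe/NH4Cl), Sandmeyer-type borylation (t-BuONO, B2pin2) and NaBO3 oxidation under non-acidic conditions.

3. **Step 7** (double allylation of an electron-rich bromophenol; risks are sluggish oxidative addition at the central ring, incomplete bis-coupling, and allyl-to-propenyl isomerisation). Fallback: bring the allyl groups in with the building blocks. Use commercial 4-allylphenol in step 5 and 4-allyl-2,6-difluorobenzaldehyde (one Stille coupling on 5) in step 4, then run the Dakin step with a non-epoxidising protocol (H2O2 with catalytic (PhSe)2), so no late-stage cross-coupling is needed.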